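## Structural features

Phylloflavan is a 3-O-acylated flavan-3-ol. Its core is a 2-aryl-3,4-dihydro-2H-chromene with a 5,7-dihydroxylated aromatic ring A, a dihydropyran ring C and a catechol ring B on C2, and the oxygen on C3 of ring C is esterified with 5-(3,4-dihydroxyphenyl)-3-hydroxypentanoic acid. Ring C carries two adjacent stereocentres, C2 (R) and C3 (S), with the aryl and acyloxy groups trans, which is the arrangement found in (+)-catechin. The third stereocentre, the chain carbinol C3 (S), is isolated: it lies five bonds from flavan C3 across a flexible ester, so no neighbouring centre can direct its formation. The fragile features are: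
- the six phenols (two catechols and the electron-rich ring A, which is also C-nucleophilic at C6 and C8), all easily oxidised;
- the benzylic C2–O1 bond, through which C2 can epimerise in base while the 4'-hydroxyl is free;
- the β-hydroxy ester, which can hydrolyse, transesterify, dehydrate to the enoate or undergo retro-aldol cleavage.

The real difficulty is therefore not the flavan, which the chiral pool supplies, but setting the remote chain carbinol under reagent control and joining the chain to a hindered secondary alcohol without exposing the β-hydroxy ester or free phenols to strong acid or base. The key step uses the fact that chain C3 is β to the ester carbonyl C1. In the (E)-enoate of O3 (chain C2=C3) that carbon is the electrophilic terminus, so a boryl nucleophile can be delivered there under catalyst control and later exchanged for hydroxyl with retention.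

## Logic of the disconnections

12 ⇒ 11. The six phenolic O–H bonds are exchanged for O–CH2Ph bonds. Free phenols would be oxidised, C-alkylated or deprotonated in every earlier step, and a single type of protecting group that leaves under neutral hydrogenolysis keeps the end game to one operation. The gain is a lipophilic, base-tolerant intermediate. The forward step must cleave six aryl benzyl ethers without touching the ester, the secondary alcohol or the benzylic C2–O1 bond of ring C.

11 ⇒ 10. The chain C3–O bond is replaced by a C3–B bond. An oxygen nucleophile cannot be added to an enoate with useful enantiocontrol and would be lost again by β-elimination, whereas a boryl group adds irreversibly and serves as a masked hydroxyl. The gain is that the stereogenic C–O bond follows from a C–B bond. The forward step must be stereospecific (retention) and mild enough for the ester.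

10 ⇒ 8 + 9. The chain C3–B and C2–H bonds are cut, which restores the chain C2=C3 double bond. This removes the only stereocentre the chiral pool does not provide and leaves a flat, achiral chain on a chiral alcohol. The forward step must place boron on C3 only and select one alkene face under catalyst control, which requires a geometrically uniform (E)-alkene.

8 ⇒ 4 + 7. The chain C2=C3 bond is cut. This is the most convergent cut of the chain: one half carries the ring system and a phosphonate, the other the second catechol, and both are of similar size. The forward olefination must be E-selective and use a base weak enough to spare the acyloxy group on ring C and the enolisable aldehyde.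

4 ⇒ 2 + 3. The ester bond O3–C1 is cut. The two-carbon phosphonate unit is attached first so that the later olefination builds the enoate directly on the flavan and no chain hydroxyl ever needs protection. The forward step must acylate a hindered secondary alcohol next to the C2 aryl group under neutral conditions; the ring C3–O bond is not broken, so the configuration is safe.

2 ⇒ 1. Four phenolic O–benzyl bonds are cut. This leads back to the natural product, which supplies both ring-C stereocentres. The forward step must favour O- over C-alkylation on ring A and leave the aliphatic 3-hydroxyl free, which the difference in acidity provides.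

7 ⇒ 6 ⇒ 5. The aldehyde is traced to the ester oxidation level, and then two ether O–benzyl bonds and one ester O–benzyl bond are cut. All three benzyl groups go on in one operation and the ester benzyl is removed in the reduction. The forward reduction must stop at the aldehyde.

## Other disconnections considered

Alternative 1: The cut runs through ring C at O1–C2 and C3–C4. In the forward sense 3,5-bis(benzyloxy)-2-(hydroxymethyl)phenol A2 would lose water on heating or with mild acid to give the o-quinone methide A3. This would be trapped in an inverse-electron-demand hetero-Diels–Alder reaction by the (E)-enol ester A4, the 2-arylvinyl ester of the O-benzylated (S)-hydroxy acid, to give hepta-O-benzylphylloflavan A1.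
- In its favour: two ring bonds, ring C and the 2,3-trans relationship (from the E geometry in a suprafacial addition) would arise in one step with the side chain already attached. No natural flavan-3-ol is needed. In bonds formed per step it is the stronger plan, and its final hydrogenolysis is the equal of the chosen one.
- Against it, stereocontrol: the only stereocentre of A4 is the remote chain carbinol, so it cannot choose between the two faces of the dienophile. A1 should therefore form together with its (2S,3R) diastereomer in nearly equal amounts unless a chiral catalyst for this dienophile class were found.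
- Against it, regiochemistry: the required orientation depends on the electron-rich aryl group overriding the opposing donor effect of the enol-ester oxygen, which also makes A4 a sluggish partner while A3 is prone to oligomerise.
- Against it, the chain: A4 still contains the chain stereocentre, which would have to be made by a separate asymmetric step, so this plan moves that problem but does not solve it.
- Comparison: the mechanism is less secure in absolute stereocontrol, and the step count is higher because A2, the enantiopure acid and a geometrically pure enol ester must all be prepared.

Alternative 2: The cut is at C3–O (with C2–H) of ring C. In the forward sense the achiral 4H-flavene A6 would be hydroborated with monoisopinocampheylborane A7 and oxidised to give 5,7,3',4'-tetra-O-benzyl-(+)-catechin A5, which is the same compound as 2.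
- In its favour: both ring-C stereocentres would come from an achiral precursor. The enol-ether polarisation places boron on C3, and syn addition followed by retentive oxidation gives the trans 3-ol. Either enantiomeric series would be accessible, and in that independence from the natural product it is the better plan.
- Its mechanistic logic (boron as a hydroxyl surrogate, oxidation with retention) is the same as that of the chosen plan, and equally sound.
- Against it here: A5 is one step from an inexpensive natural product. A6 would take several steps to make and is sensitive to double-bond migration and oxidation. The reagent A7 is stoichiometric, and its face selectivity on a trisubstituted aryl enol ether is not assured.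
- The step also leaves the chain stereocentre untouched, so it could only replace step 1, not the key step; steps 2 to 8 would still follow.
- Comparison: it adds several steps and a stereochemical risk for a compound the chiral pool already supplies.

Alternative 3: The cuts are the chain C1–C2 bond and the ester bond O3–C1. In the forward sense the tetracarbonylcobaltate anion [Co(CO)4]−, generated from Co2(CO)8, would open the (S)-epoxide A9 at its CH2 group. Carbon monoxide A11 would insert, and the acylcobalt species would transfer the acyl group to O3 of A5, giving hexa-O-benzylphylloflavan A8, which is the same compound as 11.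
- In its favour: it is the most convergent assembly and forms two skeletal bonds at once. No bond to the stereocentre is touched, so the configurational purity of A8 would equal that of A9, and hydrolytic kinetic resolution is expected to supply A9 in very high purity. On stereochemical security it is the equal of the chosen plan, or better.
- It would reach A8 without a boron stage, which saves one step after the coupling.
- Against it here: this carbonylation is established with simple alcohols used in large excess, not with a hindered secondary alcohol as the limiting partner. The internal alkoxide can capture the acyl group first and give the β-lactone A10, and cobalt hydride species can isomerise A9 to a ketone. Pressurised A11 is also required.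
- A9 would need its own synthesis of several steps, including a resolution that discards half the material. A two-stage variant through A10 would face the choice between acyl and alkyl cleavage with a poor nucleophile.
- Comparison: it is structurally more ambitious but mechanistically less certain at the acyl-transfer stage, and about equal in total step count once the synthesis of A9 is included.

Key step: step 6

Remark on the chemistry: the flavan part of the target has the (2R,3S), 2,3-trans configuration of (+)-catechin and the chain carbinol is S. The boron-bearing carbon of 10 also has the descriptor S (ranking C2 > C4 > B > H), so oxidation with retention leads to the S carbinol without a change of descriptor.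

Assumption: the (S)-(R) hand of the ferrocenyl bisphosphine is taken, by analogy with simple β-alkyl (E)-enoates, to deliver boron to the Si face of chain C3. This is to be confirmed on a small scale before material is committed.

## Route

Step 1
Reactants: 1 (+)-catechin
Product: 2 5,7,3',4'-tetra-O-benzyl-(+)-catechin
Conditions: BnBr (4.4 equiv), K2CO3 (5 equiv), DMF, −10 °C → rt, Ar
Reagents that add atoms: benzyl bromide, BrCc1ccccc1
Why: Williamson etherification of the four phenols; carbonate does not deprotonate the aliphatic 3-hydroxyl, so it stays free. Low temperature and exclusion of air limit C-benzylation of ring A and base-induced epimerisation at C2, which is no longer possible once the 4'-oxygen is capped.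

Step 2
Reactants: 2 5,7,3',4'-tetra-O-benzyl-(+)-catechin; 3 diethylphosphonoacetic acid
Product: 4 5,7,3',4'-tetra-O-benzyl-(+)-catechin 3-O-(diethylphosphonoacetate)
Conditions: DCC (1.6 equiv), DMAP (0.2 equiv), CH2Cl2, 0 °C → rt
Reagents that add atoms: none
Why: Steglich esterification; the carbodiimide-activated phosphonoacetic acid is a small, reactive acyl donor that should acylate the hindered O3 under DMAP catalysis, as in 3-O-acylations of benzylated flavan-3-ols. The ring C3–O bond is not broken, so C2 and C3 keep their configuration.

Step 3
Reactants: 5 3-(3,4-dihydroxyphenyl)propanoic acid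
Product: 6 benzyl 3-[3,4-bis(benzyloxy)phenyl]propanoate
Conditions: BnBr (3.3 equiv), K2CO3 (4 equiv), DMF, rt → 60 °C, Ar
Reagents that add atoms: benzyl bromide, BrCc1ccccc1
Why: One-pot SN2 O-alkylation (Williamson type) of both catechol oxygens and the carboxylate. The ester benzyl is removed in the next step, so only one kind of protecting group remains in the fragment.

Step 4
Reactants: 6 benzyl 3-[3,4-bis(benzyloxy)phenyl]propanoate
Product: 7 3-[3,4-bis(benzyloxy)phenyl]propanal
Conditions: iBu2AlH (1.1 equiv), CH2Cl2, −78 °C; MeOH, then aq. potassium sodium tartrate
Reagents that add atoms: none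
Why: Partial reduction of an ester with diisobutylaluminium hydride; the tetrahedral aluminium hemiacetal is stable at −78 °C and releases the aldehyde only on quenching. Aryl benzyl ethers are inert, and the aldehyde is used promptly.

Step 5
Reactants: 4 5,7,3',4'-tetra-O-benzyl-(+)-catechin 3-O-(diethylphosphonoacetate); 7 3-[3,4-bis(benzyloxy)phenyl]propanal
Product: 8 5,7,3',4'-tetra-O-benzyl-(+)-catechin 3-O-{(E)-5-[3,4-bis(benzyloxy)phenyl]pent-2-enoate}
Conditions: LiCl (1.5 equiv), DBU (1.2 equiv), MeCN–THF, 0 °C → rt; chromatography or crystallisation to geometric purity
Reagents that add atoms: none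
Why: Horner–Wadsworth–Emmons olefination under Masamune–Roush conditions; lithium chelation acidifies the phosphonoacetate so an amidine base suffices, which spares the flavanyl ester and the enolisable aldehyde. A stabilised phosphonate with an unbranched aldehyde should give the (E)-enoate through reversible addition and elimination from the less crowded oxaphosphetane.

Step 6
Reactants: 8 5,7,3',4'-tetra-O-benzyl-(+)-catechin 3-O-{(E)-5-[3,4-bis(benzyloxy)phenyl]pent-2-enoate}; 9 bis(pinacolato)diboron
Product: 10 5,7,3',4'-tetra-O-benzyl-(+)-catechin 3-O-{(3S)-5-[3,4-bis(benzyloxy)phenyl]-3-(4,4,5,5-tetramethyl-1,3,2-dioxaborolan-2-yl)pentanoate}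
Conditions: CuCl (5 mol%), NaOtBu (8 mol%), (S)-1-[(R)-2-(diphenylphosphino)ferrocenyl]ethyldicyclohexylphosphine (Josiphos type, 6 mol%), MeOH (2 equiv), THF, rt, Ar; short silica filtration
Reagents that add atoms: none
Why: NaOtBu converts CuCl and the bisphosphine into a ligated monovalent copper alkoxide, which undergoes σ-bond metathesis with 9 to give a nucleophilic phosphine-bound copper boryl. This adds syn across the chain C2=C3 bond of 8 with boron going to the β-carbon C3, and methanol protonates the resulting copper enolate at C2, releasing 10 and a copper methoxide that re-enters the cycle with 9. The closest known reaction type is the copper-catalysed enantioselective β-borylation of acyclic (E)-α,β-unsaturated esters with a diboron reagent, methanol and a chiral ferrocenyl bisphosphine, for which unbranched β-alkyl enoates are standard substrates. No ring is closed. The one new stereocentre, chain C3, is set by the chiral ligand alone: it shields one face of the bound enoate so that boron arrives on the Si face of C3 and gives the S boronate, while the flavan stereocentres, five or more bonds away, should neither help nor hinder much. The step needs β-regioselectivity (secured by the polarisation of the enoate), chemoselectivity (the enoate is the only electron-poor π bond; aryl benzyl ethers and the ring ether are inert to the copper boryl, and the hindered secondary ester should resist the catalytic alkoxide) and facial selectivity, which rests on the geometric purity of the (E)-alkene from step 5 because a Z isomer would be borylated on the opposite face. Because 8 is already chiral, any stereochemical leakage appears as a diastereomer of 10, which is detectable and in principle removable, not as an enantiomer. The hand of the ligand is to be confirmed on a small scale (both ligand enantiomers, Mosher esters of 11), the antipodal ligand being equally available.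

Step 7
Reactants: 10 5,7,3',4'-tetra-O-benzyl-(+)-catechin 3-O-{(3S)-5-[3,4-bis(benzyloxy)phenyl]-3-(4,4,5,5-tetramethyl-1,3,2-dioxaborolan-2-yl)pentanoate}
Product: 11 hexa-O-benzylphylloflavan, 5,7,3',4'-tetra-O-benzyl-(+)-catechin 3-O-{(3S)-5-[3,4-bis(benzyloxy)phenyl]-3-hydroxypentanoate}
Conditions: NaBO3·4H2O (5 equiv), THF–H2O (1:1), rt
Reagents that add atoms: sodium perborate tetrahydrate (NaBO3·4H2O, drawn as its peroxoborate dimer without water of crystallisation), [Na+].[Na+].O[B-]1(O)OO[B-](O)(O)OO1
Why: Oxidation of an alkylboronate by perborate; hydroperoxide adds to boron, the carbon migrates from boron to oxygen with retention, and the borate ester is hydrolysed, so the S boronate should give the S carbinol. The weakly basic medium should spare the ester and avoid dehydration or retro-aldol cleavage of the β-hydroxy ester.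

Step 8
Reactants: 11 hexa-O-benzylphylloflavan
Product: 12 phylloflavan
Conditions: H2 (1 atm), Pd(OH)2/C (20 wt%), THF–MeOH (1:1), rt; filtration under Ar
Reagents that add atoms: none
Why: Heterogeneous hydrogenolysis of six aryl benzyl ethers under neutral conditions, the usual end game for benzyl-protected flavan-3-ol esters. The aliphatic ester, the non-benzylic secondary alcohol and the ring-C ether should be retained, and no stereocentre is involved.

## Compound list

1 | (+)-catechin, (2R,3S)-2-(3,4-dihydroxyphenyl)-3,4-dihydro-2H-chromene-3,5,7-triol | O[C@H]1Cc2c(O)cc(O)cc2O[C@@H]1c1ccc(O)c(O)c1 | starting material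
2 | 5,7,3',4'-tetra-O-benzyl-(+)-catechin, (2R,3S)-5,7-bis(benzyloxy)-2-[3,4-bis(benzyloxy)phenyl]-3,4-dihydro-2H-chromen-3-ol | O[C@H]1Cc2c(OCc3ccccc3)cc(OCc3ccccc3)cc2O[C@@H]1c1ccc(OCc2ccccc2)c(OCc2ccccc2)c1 | intermediate
3 | diethylphosphonoacetic acid | OC(=O)CP(=O)(OCC)OCC | starting material
4 | 5,7,3',4'-tetra-O-benzyl-(+)-catechin 3-O-(diethylphosphonoacetate), (2R,3S) | CCOP(=O)(CC(=O)O[C@H]1Cc2c(OCc3ccccc3)cc(OCc3ccccc3)cc2O[C@@H]1c1ccc(OCc2ccccc2)c(OCc2ccccc2)c1)OCC | intermediate
5 | 3-(3,4-dihydroxyphenyl)propanoic acid (dihydrocaffeic acid) | OC(=O)CCc1ccc(O)c(O)c1 | starting material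
6 | benzyl 3-[3,4-bis(benzyloxy)phenyl]propanoate | O=C(CCc1ccc(OCc2ccccc2)c(OCc2ccccc2)c1)OCc1ccccc1 | intermediate
7 | 3-[3,4-bis(benzyloxy)phenyl]propanal | O=CCCc1ccc(OCc2ccccc2)c(OCc2ccccc2)c1 | intermediate
8 | 5,7,3',4'-tetra-O-benzyl-(+)-catechin 3-O-{(E)-5-[3,4-bis(benzyloxy)phenyl]pent-2-enoate}, (2R,3S) | O=C(/C=C/CCc1ccc(OCc2ccccc2)c(OCc2ccccc2)c1)O[C@H]1Cc2c(OCc3ccccc3)cc(OCc3ccccc3)cc2O[C@@H]1c1ccc(OCc2ccccc2)c(OCc2ccccc2)c1 | intermediate
9 | bis(pinacolato)diboron | CC1(C)OB(OC1(C)C)B1OC(C)(C)C(C)(C)O1 | starting material
10 | 5,7,3',4'-tetra-O-benzyl-(+)-catechin 3-O-{(3S)-5-[3,4-bis(benzyloxy)phenyl]-3-(4,4,5,5-tetramethyl-1,3,2-dioxaborolan-2-yl)pentanoate}, (2R,3S) in the flavan | O=C(C[C@@H](B1OC(C)(C)C(C)(C)O1)CCc1ccc(OCc2ccccc2)c(OCc2ccccc2)c1)O[C@H]1Cc2c(OCc3ccccc3)cc(OCc3ccccc3)cc2O[C@@H]1c1ccc(OCc2ccccc2)c(OCc2ccccc2)c1 | intermediate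
11 | hexa-O-benzylphylloflavan, 5,7,3',4'-tetra-O-benzyl-(+)-catechin 3-O-{(3S)-5-[3,4-bis(benzyloxy)phenyl]-3-hydroxypentanoate} | O=C(C[C@@H](O)CCc1ccc(OCc2ccccc2)c(OCc2ccccc2)c1)O[C@H]1Cc2c(OCc3ccccc3)cc(OCc3ccccc3)cc2O[C@@H]1c1ccc(OCc2ccccc2)c(OCc2ccccc2)c1 | intermediate
12 | phylloflavan, (2R,3S)-2-(3,4-dihydroxyphenyl)-5,7-dihydroxy-3,4-dihydro-2H-chromen-3-yl (3S)-5-(3,4-dihydroxyphenyl)-3-hydroxypentanoate | O=C(C[C@@H](O)CCc1ccc(O)c(O)c1)O[C@H]1Cc2c(O)cc(O)cc2O[C@@H]1c1ccc(O)c(O)c1 | target

## Step count and least certain steps

Total: 8 steps. Longest linear sequence: 6 steps (1 → 2 → 4 → 8 → 10 → 11 → 12, or equally 5 → 6 → 7 → 8 → 10 → 11 → 12).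

Step 6 (key step). The most likely failure is insufficient facial discrimination. It could come from a background addition by copper boryl that has lost the bisphosphine, from traces of Z-enoate, or from a mismatch between ligand and the bulky chiral ester. Slow turnover is the second risk, because the large lipophilic ester crowds the copper–enoate complex and gives the catalytic alkoxide time to methanolyse the ester.

The fallback replaces conjugate borylation by enantioselective ketone hydrogenation. It sets out from 6 and 2 and returns to the route at 11.
- Saponification of 6 (LiOH, THF–H2O) would give 3-[3,4-bis(benzyloxy)phenyl]propanoic acid F1.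
- Condensation of F1 with Meldrum's acid (DCC, DMAP, CH2Cl2) would give 5-{3-[3,4-bis(benzyloxy)phenyl]-1-hydroxypropylidene}-2,2-dimethyl-1,3-dioxane-4,6-dione F2.
- Heating F2 with 2 in toluene releases an acylketene, which even a hindered alcohol should trap, giving 5,7,3',4'-tetra-O-benzyl-(+)-catechin 3-O-{5-[3,4-bis(benzyloxy)phenyl]-3-oxopentanoate} F3.
- Hydrogenation of F3 with RuCl2[(S)-BINAP] (BINAP = 2,2'-bis(diphenylphosphino)-1,1'-binaphthyl) under H2 in CH2Cl2–MeOH should reduce the ketone to the S carbinol, the sense known for unbranched β-keto esters, and give 11. Homogeneous ruthenium does not cleave benzyl ethers.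

Step 5. The most likely failures are incomplete E selectivity, which would pass directly into the stereochemical outcome of step 6, and base-induced side reactions (self-aldol condensation of 7, or elimination of the acyloxy group from ring C).

The fallback changes the order of bond formation. It sets out from 7 and 2 and returns at 8.
- Olefination of 7 with triethyl phosphonoacetate (NaH, THF, 0 °C) would give ethyl (E)-5-[3,4-bis(benzyloxy)phenyl]pent-2-enoate F4, which is purified to a single geometric isomer as a small molecule.
- Saponification (LiOH, THF–H2O) would give (E)-5-[3,4-bis(benzyloxy)phenyl]pent-2-enoic acid F5.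
- Steglich esterification of F5 with 2 (DCC, DMAP, CH2Cl2) would give 8, so the flavan never meets the olefination base.

Step 4. The most likely failure is over-reduction to the primary alcohol if the tetrahedral aluminium intermediate collapses before the quench, or incomplete conversion if less hydride is used to avoid that.

The fallback is full reduction followed by reoxidation. It sets out from 6 and returns at 7.
- LiAlH4 in THF at 0 °C would give 3-[3,4-bis(benzyloxy)phenyl]propan-1-ol F6.
- Dess–Martin periodinane in CH2Cl2 would oxidise F6 to 7.

Step 8. The most likely failures are incomplete removal of all six benzyl groups as the partly deprotected material becomes more polar and binds the catalyst, slow hydrogenolytic opening of ring C at the benzylic C2–O1 bond on prolonged exposure, and air oxidation of the catechols during work-up.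

The fallback is Lewis-acid debenzylation in place of reduction. It sets out from 11 and arrives at 12, and no new compound is made on the way. BCl3 with pentamethylbenzene as cation scavenger in CH2Cl2 at −78 °C, followed by a methanol quench, should cleave aryl benzyl ethers at a temperature where esters and secondary alcohols are tolerated.

## Further compounds

F1 | step 6 | 3-[3,4-bis(benzyloxy)phenyl]propanoic acid | OC(=O)CCc1ccc(OCc2ccccc2)c(OCc2ccccc2)c1
F2 | step 6 | 5-{3-[3,4-bis(benzyloxy)phenyl]-1-hydroxypropylidene}-2,2-dimethyl-1,3-dioxane-4,6-dione | CC1(C)OC(=O)C(=C(O)CCc2ccc(OCc3ccccc3)c(OCc3ccccc3)c2)C(=O)O1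
F3 | step 6 | 5,7,3',4'-tetra-O-benzyl-(+)-catechin 3-O-{5-[3,4-bis(benzyloxy)phenyl]-3-oxopentanoate} | O=C(CC(=O)CCc1ccc(OCc2ccccc2)c(OCc2ccccc2)c1)O[C@H]1Cc2c(OCc3ccccc3)cc(OCc3ccccc3)cc2O[C@@H]1c1ccc(OCc2ccccc2)c(OCc2ccccc2)c1
F4 | step 5 | ethyl (E)-5-[3,4-bis(benzyloxy)phenyl]pent-2-enoate | CCOC(=O)/C=C/CCc1ccc(OCc2ccccc2)c(OCc2ccccc2)c1
F5 | step 5 | (E)-5-[3,4-bis(benzyloxy)phenyl]pent-2-enoic acid | OC(=O)/C=C/CCc1ccc(OCc2ccccc2)c(OCc2ccccc2)c1
F6 | step 4 | 3-[3,4-bis(benzyloxy)phenyl]propan-1-ol | OCCCc1ccc(OCc2ccccc2)c(OCc2ccccc2)c1
F0 | step 8 | none | none
A1 | alternative 1 | hepta-O-benzylphylloflavan | O=C(C[C@@H](OCc1ccccc1)CCc1ccc(OCc2ccccc2)c(OCc2ccccc2)c1)O[C@H]1Cc2c(OCc3ccccc3)cc(OCc3ccccc3)cc2O[C@@H]1c1ccc(OCc2ccccc2)c(OCc2ccccc2)c1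
A2 | alternative 1 | 3,5-bis(benzyloxy)-2-(hydroxymethyl)phenol | OCc1c(O)cc(OCc2ccccc2)cc1OCc1ccccc1
A3 | alternative 1 | 3,5-bis(benzyloxy)-6-methylidenecyclohexa-2,4-dien-1-one (o-quinone methide) | C=C1C(=O)C=C(OCc2ccccc2)C=C1OCc1ccccc1
A4 | alternative 1 | (E)-2-[3,4-bis(benzyloxy)phenyl]ethenyl (3S)-3-(benzyloxy)-5-[3,4-bis(benzyloxy)phenyl]pentanoate | O=C(C[C@@H](OCc1ccccc1)CCc1ccc(OCc2ccccc2)c(OCc2ccccc2)c1)O/C=C/c1ccc(OCc2ccccc2)c(OCc2ccccc2)c1
A5 | alternative 2 | 5,7,3',4'-tetra-O-benzyl-(+)-catechin (identical with 2) | O[C@H]1Cc2c(OCc3ccccc3)cc(OCc3ccccc3)cc2O[C@@H]1c1ccc(OCc2ccccc2)c(OCc2ccccc2)c1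
A6 | alternative 2 | 5,7-bis(benzyloxy)-2-[3,4-bis(benzyloxy)phenyl]-4H-chromene | C1(c2ccc(OCc3ccccc3)c(OCc3ccccc3)c2)=CCc2c(OCc3ccccc3)cc(OCc3ccccc3)cc2O1
A7 | alternative 2 | monoisopinocampheylborane (enantiomer derived from (+)-α-pinene drawn; the hand needed is not assigned) | B[C@@H]1C[C@@H]2C[C@H]([C@H]1C)C2(C)C
A8 | alternative 3 | hexa-O-benzylphylloflavan with the chain hydroxyl free (identical with 11) | O=C(C[C@@H](O)CCc1ccc(OCc2ccccc2)c(OCc2ccccc2)c1)O[C@H]1Cc2c(OCc3ccccc3)cc(OCc3ccccc3)cc2O[C@@H]1c1ccc(OCc2ccccc2)c(OCc2ccccc2)c1
A9 | alternative 3 | (S)-2-{2-[3,4-bis(benzyloxy)phenyl]ethyl}oxirane | C1O[C@H]1CCc1ccc(OCc2ccccc2)c(OCc2ccccc2)c1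
A10 | alternative 3 | (S)-4-{2-[3,4-bis(benzyloxy)phenyl]ethyl}oxetan-2-one | O=C1C[C@H](CCc2ccc(OCc3ccccc3)c(OCc3ccccc3)c2)O1
A11 | alternative 3 | carbon monoxide | [C-]#[O+]
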